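**Assumption (one line):** the benzyl ethers 2, 7 and 11 are bought; the sense of induction of the new step 4 must be fixed in a pilot run (both antipodes of the acid are available), and the route is written for the antipode that gives (3S).

## Retrosynthetic overview

1. Target ⇐ removal of five O-benzyl groups; the (E)-stilbene arm ⇐ Heck coupling of an aryl bromide with 3,5-bis(benzyloxy)styrene.
2. The (S)-1,1,2-triarylethane ⇐ reductive opening of the benzylic O1–C2 bond of a (2S,3S)-2,3-diaryl-2,3-dihydrobenzofuran; the ring oxygen is the phenol of the central ring.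
3. Key disconnection: the O1–C2 bond of that ring, closed by a chiral-acid-catalysed asymmetric cycloisomerisation of a 2-hydroxy triarylethene; this closure fixes C3, the only stereocentre of the target.
4. Triarylethene ⇐ Horner–Wadsworth–Emmons olefination of a diarylmethylphosphonate with 2,4-bis(benzyloxy)benzaldehyde; phosphonate ⇐ ortho-quinone methide ⇐ benzhydrol ⇐ aryl Grignard plus 5-bromo-2-hydroxy-3-methoxybenzaldehyde.
5. Ring order: all four benzene rings are bought; the only ring made is the dihydrofuran (step 4), which is opened again in step 5.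

## Route

Step 1
Reactants: 1 5-bromo-2-hydroxy-3-methoxybenzaldehyde; 2 1-(benzyloxy)-4-bromo-2-methoxybenzene
Product: 4 rac-[4-(benzyloxy)-3-methoxyphenyl](5-bromo-2-hydroxy-3-methoxyphenyl)methanol, via arylmagnesium bromide 3 (not isolated)
Conditions: 2, Mg, THF, 40 °C; add 3 (2.3 equiv) to 1, THF, 0 °C to rt; aq NH4Cl
Reagents that add atoms: none
Why: Grignard addition to the aldehyde; the first equivalent only deprotonates the phenol and the magnesium phenoxide then takes up the second, while the aryl bromide of 1 is inert at this temperature.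

Step 2
Reactants: 4 rac-[4-(benzyloxy)-3-methoxyphenyl](5-bromo-2-hydroxy-3-methoxyphenyl)methanol
Product: 6 rac-diethyl {[4-(benzyloxy)-3-methoxyphenyl](5-bromo-2-hydroxy-3-methoxyphenyl)methyl}phosphonate, via ortho-quinone methide 5 (not isolated)
Conditions: HP(O)(OEt)2 (3 equiv), TsOH·H2O (10 mol%), toluene, 80 °C
Reagents that add atoms: diethyl phosphite, CCO[PH](=O)OCC
Why: acid-promoted dehydration of the ortho-hydroxybenzhydrol gives the ortho-quinone methide, which is trapped by phospha-Michael (Pudovik-type) addition with re-aromatisation.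

Step 3
Reactants: 6 rac-diethyl {[4-(benzyloxy)-3-methoxyphenyl](5-bromo-2-hydroxy-3-methoxyphenyl)methyl}phosphonate; 7 2,4-bis(benzyloxy)benzaldehyde
Product: 8 2-{1-[4-(benzyloxy)-3-methoxyphenyl]-2-[2,4-bis(benzyloxy)phenyl]ethenyl}-4-bromo-6-methoxyphenol (E/Z mixture)
Conditions: KOt-Bu (2.5 equiv), THF, 0 to 40 °C; aq NH4Cl (no strong acid)
Reagents that add atoms: none
Why: Horner–Wadsworth–Emmons olefination of the phenoxide/diarylmethylphosphonate dianion, a standard way to triarylethenes; the alkene geometry does not matter because both isomers converge in step 4.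

Step 4
Reactants: 8 2-{1-[4-(benzyloxy)-3-methoxyphenyl]-2-[2,4-bis(benzyloxy)phenyl]ethenyl}-4-bromo-6-methoxyphenol
Product: 9 (2S,3S)-3-[4-(benzyloxy)-3-methoxyphenyl]-2-[2,4-bis(benzyloxy)phenyl]-5-bromo-7-methoxy-2,3-dihydro-1-benzofuran
Conditions: 3,3'-bis(2,4,6-triisopropylphenyl)-1,1'-binaphthyl-2,2'-diyl N-triflylphosphoramide (10 mol%, the antipode that gives (2S,3S)-9), toluene (0.02 M), 5 Å MS, −40 to −20 °C
Reagents that add atoms: none
Why: Proposed new method: the strong chiral acid protonates the electron-rich alkene reversibly at the diaryl carbon to give a 2,4-dialkoxybenzylic cation paired with the chiral phosphoramidate, and the neighbouring phenol, hydrogen-bonded to the same anion, traps it by O1–C2 bond formation; because the E/Z isomers and both C3-epimeric cations interconvert through the alkene and its ortho-quinone methide tautomer, the C–O ring closure selects the (3S) cation (Curtin–Hammett) and gives the trans ring, while low temperature and dilution suppress re-ionisation of the product and intermolecular trapping; the closest known reaction types are the chiral Brønsted acid catalysed intramolecular hydroalkoxylation of alkenes to cyclic ethers and the racemic acid-mediated cyclisation of 2-hydroxystilbenes to 2-aryl-2,3-dihydrobenzofurans.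

Step 5
Reactants: 9 (2S,3S)-3-[4-(benzyloxy)-3-methoxyphenyl]-2-[2,4-bis(benzyloxy)phenyl]-5-bromo-7-methoxy-2,3-dihydro-1-benzofuran
Product: 10 2-{(1S)-1-[4-(benzyloxy)-3-methoxyphenyl]-2-[2,4-bis(benzyloxy)phenyl]ethyl}-4-bromo-6-methoxyphenol
Conditions: Et3SiH (10 equiv), TFA (5 equiv), CH2Cl2, −20 °C; aq NaHCO3
Reagents that add atoms: none
Why: ionic hydrogenation; the O1–C2 bond ionises like a 2,4-dialkoxybenzyl ether and the cation is reduced by the silane at C2 only, so C3 is carried over unchanged (a C2 epimer of 9 gives the same product), and excess silane at low temperature limits proton loss from C3.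

Step 6
Reactants: 11 3,5-bis(benzyloxy)benzaldehyde
Product: 12 1,3-bis(benzyloxy)-5-ethenylbenzene
Conditions: Ph3PCH3Br (1.2 equiv), KOt-Bu (1.2 equiv), THF, 0 °C to rt
Reagents that add atoms: methyltriphenylphosphonium bromide, C[P+](c1ccccc1)(c1ccccc1)c1ccccc1.[Br-]
Why: Wittig methylenation of an aromatic aldehyde.

Step 7
Reactants: 10 2-{(1S)-1-[4-(benzyloxy)-3-methoxyphenyl]-2-[2,4-bis(benzyloxy)phenyl]ethyl}-4-bromo-6-methoxyphenol; 12 1,3-bis(benzyloxy)-5-ethenylbenzene
Product: 13 2-{(1S)-1-[4-(benzyloxy)-3-methoxyphenyl]-2-[2,4-bis(benzyloxy)phenyl]ethyl}-4-{(E)-2-[3,5-bis(benzyloxy)phenyl]ethenyl}-6-methoxyphenol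
Conditions: Pd(OAc)2 (5 mol%), P(o-tol)3 (10 mol%), NaOAc (2 equiv), DMA, 120 °C
Reagents that add atoms: none
Why: Mizoroki–Heck coupling of the aryl bromide with the styrene gives the (E)-stilbene; the free phenol and the non-acidic benzylic stereocentre tolerate the acetate base.

Step 8
Reactants: 13 2-{(1S)-1-[4-(benzyloxy)-3-methoxyphenyl]-2-[2,4-bis(benzyloxy)phenyl]ethyl}-4-{(E)-2-[3,5-bis(benzyloxy)phenyl]ethenyl}-6-methoxyphenol
Product: 14 4-[(2S)-2-{5-[(E)-2-(3,5-dihydroxyphenyl)ethenyl]-2-hydroxy-3-methoxyphenyl}-2-(4-hydroxy-3-methoxyphenyl)ethyl]benzene-1,3-diol (CNP0254096.1)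
Conditions: BCl3 (12 equiv), pentamethylbenzene (15 equiv), CH2Cl2, −78 °C; aqueous quench
Reagents that add atoms: none
Why: Lewis-acid debenzylation with a non-Lewis-basic cation scavenger removes all five benzyl ethers at −78 °C without reducing the stilbene, cleaving the two methyl ethers or touching the stereocentre.

## Compound list

1 | 5-bromo-2-hydroxy-3-methoxybenzaldehyde | COc1cc(Br)cc(C=O)c1O | starting material
2 | 1-(benzyloxy)-4-bromo-2-methoxybenzene | COc1cc(Br)ccc1OCc1ccccc1 | starting material
3 | [4-(benzyloxy)-3-methoxyphenyl]magnesium bromide | COc1cc([Mg]Br)ccc1OCc1ccccc1 | intermediate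
4 | rac-[4-(benzyloxy)-3-methoxyphenyl](5-bromo-2-hydroxy-3-methoxyphenyl)methanol | COc1cc(Br)cc(C(O)c2ccc(OCc3ccccc3)c(OC)c2)c1O | intermediate
5 | 6-{[4-(benzyloxy)-3-methoxyphenyl]methylidene}-4-bromo-2-methoxycyclohexa-2,4-dien-1-one | COC1=CC(Br)=CC(=Cc2ccc(OCc3ccccc3)c(OC)c2)C1=O | intermediate
6 | rac-diethyl {[4-(benzyloxy)-3-methoxyphenyl](5-bromo-2-hydroxy-3-methoxyphenyl)methyl}phosphonate | CCOP(=O)(OCC)C(c1ccc(OCc2ccccc2)c(OC)c1)c1cc(Br)cc(OC)c1O | intermediate
7 | 2,4-bis(benzyloxy)benzaldehyde | O=Cc1ccc(OCc2ccccc2)cc1OCc1ccccc1 | starting material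
8 | 2-{1-[4-(benzyloxy)-3-methoxyphenyl]-2-[2,4-bis(benzyloxy)phenyl]ethenyl}-4-bromo-6-methoxyphenol (E/Z mixture, no stereocentre) | COc1cc(Br)cc(C(=Cc2ccc(OCc3ccccc3)cc2OCc2ccccc2)c2ccc(OCc3ccccc3)c(OC)c2)c1O | intermediate
9 | (2S,3S)-3-[4-(benzyloxy)-3-methoxyphenyl]-2-[2,4-bis(benzyloxy)phenyl]-5-bromo-7-methoxy-2,3-dihydro-1-benzofuran | COc1cc(Br)cc2c1O[C@H](c1ccc(OCc3ccccc3)cc1OCc1ccccc1)[C@H]2c1ccc(OCc2ccccc2)c(OC)c1 | intermediate
10 | 2-{(1S)-1-[4-(benzyloxy)-3-methoxyphenyl]-2-[2,4-bis(benzyloxy)phenyl]ethyl}-4-bromo-6-methoxyphenol | COc1cc([C@H](Cc2ccc(OCc3ccccc3)cc2OCc2ccccc2)c2cc(Br)cc(OC)c2O)ccc1OCc1ccccc1 | intermediate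
11 | 3,5-bis(benzyloxy)benzaldehyde | O=Cc1cc(OCc2ccccc2)cc(OCc2ccccc2)c1 | starting material
12 | 1,3-bis(benzyloxy)-5-ethenylbenzene | C=Cc1cc(OCc2ccccc2)cc(OCc2ccccc2)c1 | intermediate
13 | 2-{(1S)-1-[4-(benzyloxy)-3-methoxyphenyl]-2-[2,4-bis(benzyloxy)phenyl]ethyl}-4-{(E)-2-[3,5-bis(benzyloxy)phenyl]ethenyl}-6-methoxyphenol | COc1cc([C@H](Cc2ccc(OCc3ccccc3)cc2OCc2ccccc2)c2cc(/C=C/c3cc(OCc4ccccc4)cc(OCc4ccccc4)c3)cc(OC)c2O)ccc1OCc1ccccc1 | intermediate
14 | 4-[(2S)-2-{5-[(E)-2-(3,5-dihydroxyphenyl)ethenyl]-2-hydroxy-3-methoxyphenyl}-2-(4-hydroxy-3-methoxyphenyl)ethyl]benzene-1,3-diol | COc1cc([C@H](Cc2ccc(O)cc2O)c2cc(/C=C/c3cc(O)cc(O)c3)cc(OC)c2O)ccc1O | target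

## Step count and risks

Total steps: 8. Longest linear sequence: 7 (steps 1, 2, 3, 4, 5, 7, 8; step 6 is a one-step side branch).

**Step 4 (proposed new reaction).** The acid may fail to give useful enantioselectivity, or the product may re-ionise and racemise. The fallback uses known chemistry and sets out from 8: asymmetric transfer hydrogenation of the ortho-hydroxy 1,1-diarylalkene with (R)- or (S)-3,3'-bis(2,4,6-triisopropylphenyl)-1,1'-binaphthyl-2,2'-diyl hydrogen phosphate (5 mol%) and diethyl 2,6-dimethyl-1,4-dihydropyridine-3,5-dicarboxylate in CH2Cl2. The phosphoric acid turns 8 into its ortho-quinone methide tautomer and directs hydride delivery to the diaryl carbon. This comes back to the route at 10, so the ring is never closed and step 5 drops out. Compounds outside the list: none F0.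

**Step 5 (ee erosion).** The C2 cation can lose the doubly benzylic C3 proton to give 8, which an achiral acid would then reduce to racemic material. The fallback sets out from 9 and replaces substrate-controlled, stereoretentive cleavage by a catalyst-controlled, enantioconvergent one. Compound 9 is warmed (0 to 25 °C) with the chiral phosphoric acid of the preceding fallback and the same dihydropyridine. Ionised 9 and any 8 formed by proton loss both drain through the ortho-quinone methide, which is reduced under control of the chiral acid, so the stereocentre no longer depends on retention. It comes back at 10. Compounds outside the list: none F0.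

**Step 3 (olefination).** The hindered dianion and the electron-rich, ortho-substituted aldehyde may react poorly. The fallback sets out from 4: oxidation with MnO2 in CH2Cl2 gives the ketone [4-(benzyloxy)-3-methoxyphenyl](5-bromo-2-hydroxy-3-methoxyphenyl)methanone F1. A crossed McMurry coupling of this ketone with 7 (2 equiv) using TiCl4, Zn and pyridine in refluxing THF (low-valent titanium, which tolerates the aryl bromide and the free phenol) then gives the triarylethene, coming back to the route at 8.

## Further compounds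

F1 | step 3 | [4-(benzyloxy)-3-methoxyphenyl](5-bromo-2-hydroxy-3-methoxyphenyl)methanone | COc1cc(Br)cc(C(=O)c2ccc(OCc3ccccc3)c(OC)c2)c1O
F0 | step 4 | none | none
F0 | step 5 | none | none
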